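One mole of substrate that has reacted is my unit, and I ask what it costs in reagent: single product can take up more reagent on its way to bis, tris and tetra adduct.

| flask | substrate | reagent | remark | time |
|---|---|---|---|---|
| beta | 0.20 M (fed, over 12 h) | 0.30 M | run made earlier; the fed solution adds 0.20 times the starting volume |  |
| theta | 0.45 M (fed, over 12 h) | 0.30 M | run made earlier; the fed solution adds 0.20 times the starting volume |  |
| flask | 0.30 M (fed, over 12 h) | 0.300 M | the fed solution adds 0.20 times the starting volume | 12 h |

- beta (time / h: substrate / %, single product / %): 0.833: 5.2, 0.5; 2.00: 10.4, 2.8; 4.00: 15.2, 9.0; 6.00: 19.2, 11.0; 8.00: 24.4, 15.4; 12.0: 40.1, 19.2; 15.0: 31.3, 20.8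
- theta (time / h: substrate / %, single product / %): 0.833: 5.8, 0; 2.00: 8.9, 2.3; 4.00: 17.0, 7.1; 6.00: 24.4, 10.3; 8.00: 34.0, 14.2; 12.0: 62.5, 15.9; 15.0: 60.7, 18.6

(scatter of a reading: 1 percentage point)

1. substrate at 12 h, in percent of the substrate charged
2. single product at 12 h, in percent of the substrate charged
3. bis adduct at 12 h, in percent of the substrate charged
4. tris adduct at 12 h, in percent of the substrate charged

First, what is the cost? In the theta run, after the dose has ended, substrate goes from 62.5% at 12.0 h to 60.7% at 15.0 h, so I count its reagent charge as taken up by then. That reading gives 1.70 for the reagent cost c, the moles of reagent taken up per mole of substrate reacted.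

Second, who is short in the flask? At that cost its substrate charge asks for 0.509 M of reagent, more than the 0.300 M charged, so reagent is the limiting reagent. By this count, substrate stops near 41.1%.

Third, how far does the flask get by 12 h? The beta and theta runs have converted 0.120 M and 0.169 M at that time. My straight line between them gives 0.139 M for the flask, which leaves 53.5% substrate, above that stopping point.

The forecast says 51% substrate, 2.5 percentage points below mine, with 18% single product, 21% bis adduct and 9% tris adduct, and adds: “The bis/tris split is not measured, so it is loose.”

The flask gives 50.1% substrate, 18.8% single product, 23.2% bis adduct and 4.52% tris adduct.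

    substrate + reagent → single product (k = 0.0304 M⁻¹ min⁻¹)
    reagent + tris adduct → tetra adduct (k = 0.0260 M⁻¹ min⁻¹)
    reagent + single product → bis adduct (k = 0.0413 M⁻¹ min⁻¹)
    reagent + bis adduct → tris adduct (k = 0.0100 M⁻¹ min⁻¹)

At 5.32 h in the flask, reagent is used 1.4 times as fast by substrate as by single product. At that time the half-life of single product by its step to bis adduct is 1.8 h, shorter than the 12 h of the run. At 12.0 h the flask's cost c is 1.85, above the 1.70 from theta, and at 120 h its substrate stands at 45.8%, above 41.1%. In a neighbour flask, the same flask with 0.75 M of reagent, c is 2.65 at 12.0 h.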